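The vessel changes from tank to closed flask to dosed flask while the charge stays the same, and you follow how much open intermediate remains when the mixture leaves or the run stops.

    reagent + catalyst intermediate → second catalyst + product (k1 = 940 L mol⁻¹ s⁻¹)
    second catalyst + second catalyst ⇌ resting dimer (K2 = 940 L mol⁻¹, k2 = 87 L mol⁻¹ s⁻¹)
    substrate + free catalyst → free catalyst + open intermediate (k3 = 2500 L mol⁻¹ s⁻¹)
    second catalyst + open intermediate ⇌ catalyst intermediate (K4 = 130 L mol⁻¹, k4 = 150 L mol⁻¹ s⁻¹)

| flask | substrate | reagent | free catalyst | second catalyst | remark | time |
|---|---|---|---|---|---|---|
| teal | 0.050 M | 0.0750 M | 0.50 mM | 1.0 mM | one stirred flow tank at steady state, fed with the mixture as stated, mean residence time 8.0 s |  |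
| ochre | 0.050 M | 0.0750 M | 0.50 mM | 1.0 mM | one stirred flow tank at steady state, fed with the mixture as stated, mean residence time 40.0 s |  |
| red | 0.050 M | 0.0750 M | 0.50 mM | 1.0 mM | everything together in a closed stirred flask, run for 8.0 s | 8.0 s |
| grey | 0.050 M (fed, over 6.40 s) | 0.0750 M | 0.50 mM | 1.0 mM | a stirred flask in which substrate is dosed at a steady rate over 6.40 s without added volume, worked up at 8.0 s | 8.0 s |

- where a step has two of a species, its rate is k times that concentration squared, and two are used at each turn
- the stated concentrations are those of everything mixed, before any reaction; amounts are the same in each set-up
- the feed brings no volume worth counting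
- run time (red): 8.0 s

- the set-up with the highest amount of open intermediate at the outlet or at the end, in percent of the substrate put in ("none" if the first two lie within 2 percentage points) (teal / ochre / red / grey / none)
- amount of open intermediate at the outlet or at the end, in percent of the substrate put in, teal
- amount of open intermediate at the outlet or at the end, in percent of the substrate put in, ochre
- amount of open intermediate at the outlet or at the end, in percent of the substrate put in, red
- amount of open intermediate at the outlet or at the end, in percent of the substrate put in, grey

- **Fastest rung.** Catalyst intermediate lasts 14.2 ms against reagent, while its way back takes 0.867 s, so nearly all captures end as product. A capture takes up one open intermediate, and the reagent step gives the second catalyst back.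
- **Second rung.** Free catalyst is not consumed, so substrate opens pseudo-first-order with a mean life of 0.800 s.
- **Third rung.** Second catalyst pairs into resting dimer on a slower clock, T = 5.75 s, and the equilibrium balance puts its floor at 0.510 mM.
- **Slowest rung.** Capture at the charged level takes 6.67 s on average, longer than T, so second catalyst falls while the capture runs.
- **The mean.** Replace that falling curve by one level, c_m: the charge divided by one plus half the run over T, taken as the floor where that quotient lies lower. For 8.0 s this gives 0.590 mM.
- **The rule.** The drain constant d is the capture rate constant times c_m, here 0.0884 s⁻¹. The exposure E is d times the time open intermediate sits. A closed flask keeps e to the minus E, and a tank keeps the opened share divided by one plus E.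
- **My reckoning.** Teal keeps 53.2%. In ochre c_m reaches the floor, so d is 0.0766 s⁻¹ and 24.1% stays. In red the open intermediate sits 7.20 s on average, which leaves 52.9%. In grey its mean age is 4.00 s, which leaves 70.2%, so grey comes out highest.
- **The forecast.** It names grey, with teal 52.2%, ochre 23.7%, red 51.5% and grey 69.5%, and says “dosing the substrate late keeps the most”.
- **The result.** The flask gives grey: teal 52.1%, ochre 23.7%, red 51.1%, grey 70.1%. With the capture step struck out both ways, grey ends at 98.3%. Read backwards over its mean age, grey's result means a drain of 0.0888 s⁻¹, beside my d of 0.0884 s⁻¹. Run teal's tank at 80.0 s and the mid-run level falls under the floor, so E becomes 6.12 and the rule gives 13.9%; that tank stands at 14.0%.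

The constants used here are invented; no experiment stands behind them.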